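**Plan** (labdane numbering: ring A = C1–C5, C10; ring B = C5–C10; C8=C17 exocyclic; chain C11–C16 on C9; acetate on C2)
1. Late cuts: the C2 acetate goes back through the 2β-alcohol and the 2-ketone to a 2α-silyl ether; the chain is cut at C12–C13 (B-alkyl Suzuki–Miyaura coupling with a (Z)-β-iodo enoate) and shortened to a C9 methyl ester (C11).
2. Core cut: both rings open together at the two ends of the C9–C10 edge of ring B, C8–C9 and C5–C10, to an acyclic (Z)-enoate with a radical precursor at C5 and a terminal alkyne C8≡C17.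
3. Enabling feature: C9 and C10 are adjacent ring-B atoms and can be one alkene; with C11 at ester level C10 is its electrophilic β-carbon, and the C8=C17 methylene is what a 6-exo-dig closure onto a terminal alkyne leaves behind.
4. Forward: the chain is built from (S)-epichlorohydrin, prenylmagnesium chloride, methyl propiolate, Me2CuLi and a butynyl Grignard reagent; ring A closes first (C5 to C10), ring B second (C9 to C8); then the chain and C2 are finished.
5. Stereochemistry: C2 comes from (S)-epichlorohydrin and steers C5, C10 and C9 in the chair-like closures (silyl ether equatorial, Z-ester enforcing trans fusion); C2 is then inverted by oxidation and equatorial hydride attack; the 13Z olefin comes from the iodo enoate and the C9=C10 Z-olefin from syn-carbocupration.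

Key step: step 8

Remark: compounds 14–16 are inconsequential epimer pairs at the carbinol carbon that becomes C5 (written without a stereo mark), because step 8 turns this carbon into a radical centre.

Step 1
Reactants: 1 (S)-epichlorohydrin; 2 prenylmagnesium chloride
Product: 4 (S)-2-(2,2-dimethylbut-3-en-1-yl)oxirane, via chlorohydrin 3 (not isolated)
Conditions: THF, −78 to 0 °C; then 5 M aq NaOH, rt
Reagents that add atoms: none
Why: The allylic Grignard reagent should attack the unsubstituted epoxide carbon through its γ-carbon (SE2′ epoxide opening), which creates the quaternary C4 and leaves the stereocentre untouched, and hydroxide then closes the chlorohydrin to the terminal epoxide (intramolecular Williamson displacement).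

Step 2
Reactants: 4 (S)-2-(2,2-dimethylbut-3-en-1-yl)oxirane; 5 methyl propiolate
Product: 7 methyl (5S)-5-hydroxy-7,7-dimethylnon-8-en-2-ynoate, via lithium methyl propiolate 6 (not isolated)
Conditions: 5, n-BuLi, THF, −78 °C; BF3·OEt2; then 4, −78 °C; H2O
Reagents that add atoms: none
Why: Yamaguchi–Hirao alkynylation: the BF3-activated epoxide should be opened at its terminal carbon by the lithium acetylide, giving the C1–C10 bond with the C2 carbinol unchanged.

Step 3
Reactants: 7 methyl (5S)-5-hydroxy-7,7-dimethylnon-8-en-2-ynoate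
Product: 8 methyl (5S)-5-[tert-butyl(dimethyl)silyl]oxy-7,7-dimethylnon-8-en-2-ynoate
Conditions: TBSCl, imidazole, DMF, rt
Reagents that add atoms: tert-butyldimethylsilyl chloride, CC(C)(C)[Si](C)(C)Cl
Why: Standard silylation of a secondary alcohol; the ether blocks lactonization of the Z-enoate made next and later holds the equatorial position in the key step.

Step 4
Reactants: 8 methyl (5S)-5-[tert-butyl(dimethyl)silyl]oxy-7,7-dimethylnon-8-en-2-ynoate
Product: 9 methyl (2Z,5R)-5-[tert-butyl(dimethyl)silyl]oxy-3,7,7-trimethylnona-2,8-dienoate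
Conditions: Me2CuLi (from MeLi, CuI), THF, −78 °C; MeOH quench at −78 °C
Reagents that add atoms: lithium dimethylcuprate, [Li+].C[Cu-]C
Why: Syn-carbocupration of the ynoate followed by protonation with retention at low temperature should install the C20 methyl and place the C1 methylene cis to the ester (Z).

Step 5
Reactants: 9 methyl (2Z,5R)-5-[tert-butyl(dimethyl)silyl]oxy-3,7,7-trimethylnona-2,8-dienoate
Product: 11 methyl (2Z,5R)-5-[tert-butyl(dimethyl)silyl]oxy-3,7,7-trimethyl-8-oxooct-2-enoate, via ozonide 10 (not isolated)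
Conditions: O3, CH2Cl2, −78 °C (Sudan Red end point); then PPh3, −78 °C to rt
Reagents that add atoms: ozone, [O-][O+]=O
Why: Ozonolysis with reductive work-up; the terminal vinyl group should react well before the electron-poor trisubstituted enoate, giving the non-enolizable neopentyl aldehyde at C5.

Step 6
Reactants: 11 methyl (2Z,5R)-5-[tert-butyl(dimethyl)silyl]oxy-3,7,7-trimethyl-8-oxooct-2-enoate; 12 (4-bromobut-1-yn-1-yl)trimethylsilane
Product: 15 methyl (2Z,5R)-5-[tert-butyl(dimethyl)silyl]oxy-8-hydroxy-3,7,7-trimethyldodec-2-en-11-ynoate, via Grignard reagent 13 (not isolated), via silyl alkynol 14 (not isolated)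
Conditions: 12, Mg, THF; add to 11, THF, −78 °C; then MeOH, K2CO3 (cat.), rt
Reagents that add atoms: none
Why: Grignard addition should take the aldehyde at −78 °C in preference to the conjugated β,β-disubstituted ester, and carbonate in methanol then removes the alkynyl silyl group; the new carbinol centre forms as both epimers, which does not matter.

Step 7
Reactants: 15 methyl (2Z,5R)-5-[tert-butyl(dimethyl)silyl]oxy-8-hydroxy-3,7,7-trimethyldodec-2-en-11-ynoate
Product: 16 methyl (2Z,5R)-5-[tert-butyl(dimethyl)silyl]oxy-3,7,7-trimethyl-8-(phenoxycarbonothioyloxy)dodec-2-en-11-ynoate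
Conditions: PhOC(S)Cl, pyridine, DMAP (cat.), CH2Cl2, 0 °C to rt
Reagents that add atoms: O-phenyl chlorothionoformate, S=C(Cl)Oc1ccccc1
Why: Acylation of the secondary alcohol gives the thionocarbonate, the usual Barton–McCombie precursor of a secondary alkyl radical.

Step 8
Reactants: 16 methyl (2Z,5R)-5-[tert-butyl(dimethyl)silyl]oxy-3,7,7-trimethyl-8-(phenoxycarbonothioyloxy)dodec-2-en-11-ynoate
Product: 17 methyl 2α-[tert-butyl(dimethyl)silyl]oxydrim-8(12)-en-11-oate (2S,5S,9S,10S)
Conditions: Bu3SnH (1.3 equiv), AIBN (0.2 equiv), syringe pump over 8 h into 16 (0.005 M), degassed PhMe, 100 °C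
Reagents that add atoms: none
Why: Bu3Sn• adds to the thiocarbonyl sulfur of 16 and β-scission frees the secondary C5 radical, which adds to C10 (the β-carbon of the acrylate); the resulting C9 α-ester radical adds to C8 of the alkyne, and the C17 vinyl radical takes hydrogen from Bu3SnH to leave the exocyclic methylene. The closest known reaction type is the Barton–McCombie-initiated tin hydride tandem radical cyclization in which a Giese-type ring closure onto an enoate is followed by capture of the α-carbonyl radical by an alkyne. Ring A closes 6-exo-trig (C5 to C10) and ring B closes 6-exo-dig (C9 to C8). C10 and C5 are set in the first chair-like transition state, where the C2 silyl ether and the C6 arm sit equatorial and the (Z)-ester, cis to C1, would suffer A(1,3) strain against C2 if the acrylate arm were axial, so C9 stays equatorial, C20 goes axial and the fusion becomes trans; the sense relative to C2 follows because the other chair would place the silyl ether syn-axial to the axial C4 methyl. C9 is set in the second chair-like closure, in which the planar ester-bearing radical keeps the ester equatorial (β) and H9 ends axial (α). The step needs attack at C10 and not at C9 (7-endo), and both closures must outrun hydrogen transfer and a 1,5-hydrogen shift from C1; the ester polarization of C9=C10, the gem-dimethyl group at C4 and slow addition of the hydride at high dilution are there to secure this.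

Step 9
Reactants: 17 methyl 2α-[tert-butyl(dimethyl)silyl]oxydrim-8(12)-en-11-oate
Product: 18 2α-[tert-butyl(dimethyl)silyl]oxydrim-8(12)-en-11-ol
Conditions: DIBAL-H (2.5 equiv), CH2Cl2, −78 to 0 °C; Rochelle salt
Reagents that add atoms: none
Why: Hydride reduction of the ester to the primary alcohol under non-basic conditions, so the β,γ-alkene should not move into conjugation and C9 should not epimerize.

Step 10
Reactants: 18 2α-[tert-butyl(dimethyl)silyl]oxydrim-8(12)-en-11-ol
Product: 19 2α-[tert-butyl(dimethyl)silyl]oxydrim-8(12)-en-11-al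
Conditions: Dess–Martin periodinane, NaHCO3, CH2Cl2, 0 °C to rt
Reagents that add atoms: none
Why: Buffered Dess–Martin oxidation should give the β,γ-unsaturated aldehyde without enolization at C9.

Step 11
Reactants: 19 2α-[tert-butyl(dimethyl)silyl]oxydrim-8(12)-en-11-al
Product: 20 2α-[tert-butyl(dimethyl)silyl]oxy-13,14,15,16-tetranorlabda-8(17),11-diene
Conditions: Ph3PCH3Br, KHMDS, THF, 0 °C; then 19, −78 to 0 °C
Reagents that add atoms: methyltriphenylphosphonium bromide, C[P+](c1ccccc1)(c1ccccc1)c1ccccc1.[Br-]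
Why: Wittig methylenation adds C12; fast addition of the ylide at low temperature should leave the C9 configuration intact.

Step 12
Reactants: 21 methyl but-2-ynoate
Product: 22 methyl (2Z)-3-iodobut-2-enoate
Conditions: NaI, AcOH, 110 °C
Reagents that add atoms: sodium iodide, [Na+].[I-]
Why: Conjugate addition of iodide and anti protonation (hydroiodination of an ynoate) should give the (Z)-β-iodo enoate.

Step 13
Reactants: 20 2α-[tert-butyl(dimethyl)silyl]oxy-13,14,15,16-tetranorlabda-8(17),11-diene; 22 methyl (2Z)-3-iodobut-2-enoate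
Product: 24 methyl (13Z)-2α-[tert-butyl(dimethyl)silyl]oxylabda-8(17),13-dien-15-oate, via alkylborane 23 (not isolated)
Conditions: 9-BBN, THF, 0 °C to rt; then 22, Pd(dppf)Cl2 (5 mol%), AsPh3, Cs2CO3, DMF/H2O, rt
Reagents that add atoms: none
Why: Anti-Markovnikov hydroboration should take the monosubstituted C11=C12 before the more hindered 1,1-disubstituted C8=C17, and the B-alkyl Suzuki–Miyaura coupling joins C12 to C13 with retention of the iodide geometry (13Z).

Step 14
Reactants: 24 methyl (13Z)-2α-[tert-butyl(dimethyl)silyl]oxylabda-8(17),13-dien-15-oate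
Product: 25 methyl (13Z)-2α-hydroxylabda-8(17),13-dien-15-oate
Conditions: TBAF, THF, 0 °C to rt
Reagents that add atoms: none
Why: Fluoride cleavage of the silyl ether; ester and both alkenes should be inert.

Step 15
Reactants: 25 methyl (13Z)-2α-hydroxylabda-8(17),13-dien-15-oate
Product: 26 methyl (13Z)-2-oxolabda-8(17),13-dien-15-oate
Conditions: Dess–Martin periodinane, NaHCO3, CH2Cl2, rt
Reagents that add atoms: none
Why: Dess–Martin oxidation removes the helper stereocentre; both α-carbons are CH2 next to quaternary centres, so nothing can epimerize.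

Step 16
Reactants: 26 methyl (13Z)-2-oxolabda-8(17),13-dien-15-oate
Product: 28 (13Z)-2β-hydroxylabda-8(17),13-dien-15-oic acid, via hydroxy ester 27 (not isolated)
Conditions: NaBH4, MeOH/THF, −20 °C; then LiOH, H2O, 45 °C; 1 M HCl to pH 3
Reagents that add atoms: lithium hydroxide, [Li+].[OH-]
Why: Borohydride should attack the ketone from the α face (equatorial attack), because the axial β trajectory is blocked by the syn-axial C19 and C20 methyls, giving the axial 2β-alcohol (2R); saponification in the same pot frees the acid.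

Step 17
Reactants: 28 (13Z)-2β-hydroxylabda-8(17),13-dien-15-oic acid
Product: 30 (13Z)-2β-acetoxylabda-8(17),13-dien-15-oic acid, via mixed anhydride 29 (not isolated)
Conditions: Ac2O, pyridine, DMAP (cat.), CH2Cl2, rt to 40 °C; then H2O/THF, rt
Reagents that add atoms: acetic anhydride, CC(=O)OC(C)=O
Why: DMAP-catalysed acetylation of the hindered axial alcohol, with the acyl carboxyl anhydride that forms at C15 hydrolysed again on the aqueous hold, should give the acetoxy acid.

**Compound list**
1 | (S)-epichlorohydrin | ClC[C@@H]1CO1 | starting material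
2 | prenylmagnesium chloride (THF solution) | CC(C)=CC[Mg]Cl | starting material
3 | (S)-1-chloro-4,4-dimethylhex-5-en-2-ol | C=CC(C)(C)C[C@H](O)CCl | intermediate
4 | (S)-2-(2,2-dimethylbut-3-en-1-yl)oxirane | C=CC(C)(C)C[C@H]1CO1 | intermediate
5 | methyl propiolate | C#CC(=O)OC | starting material
6 | lithium methyl propiolate | [Li]C#CC(=O)OC | intermediate
7 | methyl (5S)-5-hydroxy-7,7-dimethylnon-8-en-2-ynoate | C=CC(C)(C)C[C@H](O)CC#CC(=O)OC | intermediate
8 | methyl (5S)-5-[tert-butyl(dimethyl)silyl]oxy-7,7-dimethylnon-8-en-2-ynoate | C=CC(C)(C)C[C@H](O[Si](C)(C)C(C)(C)C)CC#CC(=O)OC | intermediate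
9 | methyl (2Z,5R)-5-[tert-butyl(dimethyl)silyl]oxy-3,7,7-trimethylnona-2,8-dienoate | C=CC(C)(C)C[C@H](O[Si](C)(C)C(C)(C)C)C/C(C)=C\C(=O)OC | intermediate
10 | methyl (2Z,5R)-5-[tert-butyl(dimethyl)silyl]oxy-3,7-dimethyl-7-(1,2,4-trioxolan-3-yl)oct-2-enoate (ozonide) | C1(OCOO1)C(C)(C)C[C@H](O[Si](C)(C)C(C)(C)C)C/C(C)=C\C(=O)OC | intermediate
11 | methyl (2Z,5R)-5-[tert-butyl(dimethyl)silyl]oxy-3,7,7-trimethyl-8-oxooct-2-enoate | O=CC(C)(C)C[C@H](O[Si](C)(C)C(C)(C)C)C/C(C)=C\C(=O)OC | intermediate
12 | (4-bromobut-1-yn-1-yl)trimethylsilane | C[Si](C)(C)C#CCCBr | starting material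
13 | [4-(trimethylsilyl)but-3-yn-1-yl]magnesium bromide | C[Si](C)(C)C#CCC[Mg]Br | intermediate
14 | methyl (2Z,5R)-5-[tert-butyl(dimethyl)silyl]oxy-8-hydroxy-3,7,7-trimethyl-12-(trimethylsilyl)dodec-2-en-11-ynoate (C8 epimers) | C[Si](C)(C)C#CCCC(O)C(C)(C)C[C@H](O[Si](C)(C)C(C)(C)C)C/C(C)=C\C(=O)OC | intermediate
15 | methyl (2Z,5R)-5-[tert-butyl(dimethyl)silyl]oxy-8-hydroxy-3,7,7-trimethyldodec-2-en-11-ynoate (C8 epimers) | C#CCCC(O)C(C)(C)C[C@H](O[Si](C)(C)C(C)(C)C)C/C(C)=C\C(=O)OC | intermediate
16 | methyl (2Z,5R)-5-[tert-butyl(dimethyl)silyl]oxy-3,7,7-trimethyl-8-(phenoxycarbonothioyloxy)dodec-2-en-11-ynoate (C8 epimers) | C#CCCC(OC(=S)Oc1ccccc1)C(C)(C)C[C@H](O[Si](C)(C)C(C)(C)C)C/C(C)=C\C(=O)OC | intermediate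
17 | methyl 2α-[tert-butyl(dimethyl)silyl]oxydrim-8(12)-en-11-oate (2S,5S,9S,10S) | C=C1CC[C@H]2C(C)(C)C[C@H](O[Si](C)(C)C(C)(C)C)C[C@]2(C)[C@H]1C(=O)OC | intermediate
18 | 2α-[tert-butyl(dimethyl)silyl]oxydrim-8(12)-en-11-ol | C=C1CC[C@H]2C(C)(C)C[C@H](O[Si](C)(C)C(C)(C)C)C[C@]2(C)[C@H]1CO | intermediate
19 | 2α-[tert-butyl(dimethyl)silyl]oxydrim-8(12)-en-11-al | C=C1CC[C@H]2C(C)(C)C[C@H](O[Si](C)(C)C(C)(C)C)C[C@]2(C)[C@H]1C=O | intermediate
20 | 2α-[tert-butyl(dimethyl)silyl]oxy-13,14,15,16-tetranorlabda-8(17),11-diene | C=C1CC[C@H]2C(C)(C)C[C@H](O[Si](C)(C)C(C)(C)C)C[C@]2(C)[C@H]1C=C | intermediate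
21 | methyl but-2-ynoate | CC#CC(=O)OC | starting material
22 | methyl (2Z)-3-iodobut-2-enoate | C/C(I)=C/C(=O)OC | intermediate
23 | B-[2α-(tert-butyldimethylsilyloxy)-13,14,15,16-tetranorlabd-8(17)-en-12-yl]-9-borabicyclo[3.3.1]nonane | C=C1CC[C@H]2C(C)(C)C[C@H](O[Si](C)(C)C(C)(C)C)C[C@]2(C)[C@H]1CCB1C2CCCC1CCC2 | intermediate
24 | methyl (13Z)-2α-[tert-butyl(dimethyl)silyl]oxylabda-8(17),13-dien-15-oate | C=C1CC[C@H]2C(C)(C)C[C@H](O[Si](C)(C)C(C)(C)C)C[C@]2(C)[C@H]1CC/C(C)=C\C(=O)OC | intermediate
25 | methyl (13Z)-2α-hydroxylabda-8(17),13-dien-15-oate | C=C1CC[C@H]2C(C)(C)C[C@H](O)C[C@]2(C)[C@H]1CC/C(C)=C\C(=O)OC | intermediate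
26 | methyl (13Z)-2-oxolabda-8(17),13-dien-15-oate | C=C1CC[C@H]2C(C)(C)CC(=O)C[C@]2(C)[C@H]1CC/C(C)=C\C(=O)OC | intermediate
27 | methyl (13Z)-2β-hydroxylabda-8(17),13-dien-15-oate | C=C1CC[C@H]2C(C)(C)C[C@@H](O)C[C@]2(C)[C@H]1CC/C(C)=C\C(=O)OC | intermediate
28 | (13Z)-2β-hydroxylabda-8(17),13-dien-15-oic acid | C=C1CC[C@H]2C(C)(C)C[C@@H](O)C[C@]2(C)[C@H]1CC/C(C)=C\C(=O)O | intermediate
29 | acetic (13Z)-2β-acetoxylabda-8(17),13-dien-15-oic anhydride | C=C1CC[C@H]2C(C)(C)C[C@@H](OC(C)=O)C[C@]2(C)[C@H]1CC/C(C)=C\C(=O)OC(C)=O | intermediate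
30 | (13Z)-2β-acetoxylabda-8(17),13-dien-15-oic acid (2R,5S,9S,10S) | C=C1CC[C@H]2C(C)(C)C[C@@H](OC(C)=O)C[C@]2(C)[C@H]1CC/C(C)=C\C(=O)O | target

**Step count**
Total: 17 steps. Longest linear sequence: 16 steps (steps 1–11 and 13–17; step 12 is a one-step branch).

**Steps most likely to fail**

1. Step 8. Hydrogen transfer from the stannane to the C5 or the C9 radical may outrun the ring closures, a 1,5-hydrogen shift from C1 may drain the C5 radical, and the second closure may set C9 with poor selectivity. The fallback sets out from 16 and comes back at 17 by closing the rings one at a time. With the stannane present from the start at 0.05 M, only the 6-exo-trig closure should occur and the α-ester radical is reduced, giving the monocyclic ester methyl 2-[2-(but-3-yn-1-yl)-5-(tert-butyldimethylsilyloxy)-1,3,3-trimethylcyclohexyl]acetate F1. Bromoboration of the alkyne with B-bromo-9-BBN and protonolysis with acetic acid should give the 2-bromoalkene methyl 2-[2-(3-bromobut-3-en-1-yl)-5-(tert-butyldimethylsilyloxy)-1,3,3-trimethylcyclohexyl]acetate F2. Palladium-catalysed intramolecular α-alkenylation of the ester enolate (Pd2(dba)3, bulky phosphine, LiHMDS) then closes ring B as a polar 6-exo process. Kinetic protonation of the resulting dienolate at C9 from the α face returns 17.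

2. Step 13. The hydroboration may fail to discriminate between the two terminal alkenes (C11=C12 and C8=C17), and the alkylborane may transfer slowly to palladium. The fallback sets out from 20 and comes back at 24. Disiamylborane, which discriminates strongly in favour of monosubstituted alkenes, followed by NaOH/H2O2, should give the primary alcohol 2α-(tert-butyldimethylsilyloxy)-13,14,15,16-tetranorlabd-8(17)-en-12-ol F3. Iodine, PPh3 and imidazole give the iodide 12-iodo-2α-(tert-butyldimethylsilyloxy)-13,14,15,16-tetranorlabd-8(17)-ene F4. Zinc insertion (Zn, LiCl, THF) gives the alkylzinc iodide F5, and Negishi coupling with 22 (Pd(PPh3)4, THF) returns 24 with retention of the Z geometry.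

3. Step 1. The enantiopurity may erode through reversible chloride opening of the epoxide (via the symmetric 1,3-dichloropropan-2-olate), and the allylic Grignard reagent may attack partly through its α-carbon. The fallback sets out from 2 and comes back at 8, setting the stereocentre by catalysis instead of from the chiral pool. Compound 2 and ethylene oxide give 3,3-dimethylpent-4-en-1-ol F6, and Dess–Martin oxidation gives 3,3-dimethylpent-4-enal F7. Chiral phosphoric acid-catalysed propargylation with allenylboronic acid pinacol ester (catalyst enantiomer chosen for the R carbinol) gives (R)-6,6-dimethyloct-7-en-1-yn-4-ol F8. TBSCl and imidazole give the silyl ether tert-butyl[(R)-6,6-dimethyloct-7-en-1-yn-4-yl]oxydimethylsilane F9, and n-BuLi followed by methyl chloroformate returns 8.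

**Further compounds**
F1 | step 8 | methyl 2-[2-(but-3-yn-1-yl)-5-(tert-butyldimethylsilyloxy)-1,3,3-trimethylcyclohexyl]acetate | C#CCC[C@H]1C(C)(C)C[C@H](O[Si](C)(C)C(C)(C)C)C[C@]1(C)CC(=O)OC
F2 | step 8 | methyl 2-[2-(3-bromobut-3-en-1-yl)-5-(tert-butyldimethylsilyloxy)-1,3,3-trimethylcyclohexyl]acetate | C=C(Br)CC[C@H]1C(C)(C)C[C@H](O[Si](C)(C)C(C)(C)C)C[C@]1(C)CC(=O)OC
F3 | step 13 | 2α-(tert-butyldimethylsilyloxy)-13,14,15,16-tetranorlabd-8(17)-en-12-ol | C=C1CC[C@H]2C(C)(C)C[C@H](O[Si](C)(C)C(C)(C)C)C[C@]2(C)[C@H]1CCO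
F4 | step 13 | 12-iodo-2α-(tert-butyldimethylsilyloxy)-13,14,15,16-tetranorlabd-8(17)-ene | C=C1CC[C@H]2C(C)(C)C[C@H](O[Si](C)(C)C(C)(C)C)C[C@]2(C)[C@H]1CCI
F5 | step 13 | [2α-(tert-butyldimethylsilyloxy)-13,14,15,16-tetranorlabd-8(17)-en-12-yl]zinc iodide | C=C1CC[C@H]2C(C)(C)C[C@H](O[Si](C)(C)C(C)(C)C)C[C@]2(C)[C@H]1CC[Zn]I
F6 | step 1 | 3,3-dimethylpent-4-en-1-ol | C=CC(C)(C)CCO
F7 | step 1 | 3,3-dimethylpent-4-enal | C=CC(C)(C)CC=O
F8 | step 1 | (R)-6,6-dimethyloct-7-en-1-yn-4-ol | C=CC(C)(C)C[C@H](O)CC#C
F9 | step 1 | tert-butyl[(R)-6,6-dimethyloct-7-en-1-yn-4-yl]oxydimethylsilane | C=CC(C)(C)C[C@H](O[Si](C)(C)C(C)(C)C)CC#C
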